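**Strategy.** Ring B of the target (C5–C10, labdane numbering) is treated as a Diels–Alder retron: the C8–C9 and C5–C10 bonds are cut together, with C11 carried as a formyl activator and C17 as a benzyloxymethyl group. A single Me2AlCl-promoted intramolecular cycloaddition of an acyclic (2E,8E,10E)-trienal folds the chain into the trans-decalin, closing ring B at C8–C9 and fixing C5, C9 and quaternary C10 under control of the lone C3 carbinol centre, set earlier by reagent-controlled prenylboration. The adduct is then hydrogenated, C11 is extended by methylenation and B-alkyl Suzuki coupling to the Z-enoate, and C17 is oxidised and equilibrated to the equatorial aldehyde.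

Key step: step 8

Remark on numbering: labdane numbering is used for all intermediates (ring A = C1–C5, C10; ring B = C5–C10; C17 on C8; C11–C16 side chain; C20 on C10). The target is (3R,5S,8S,9R,10S), with the C3 hydroxyl, the C9 chain and the C8 formyl group all equatorial.

Remark on the chemistry: (−)-Ipc2BOMe, derived from (+)-α-pinene, is assumed to deliver the 6R carbinol 5, by analogy with its allyl congener; the antipodal borane would serve if the sense proved opposite.

Step 1
Reactants: 1 geranyl acetate
Product: 3 (2E)-3-methyl-6-oxohex-2-en-1-yl acetate, via secondary ozonide 2 (not isolated)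
Conditions: O3 (1.0 equiv), CH2Cl2, −78 °C; then Me2S, −78 °C to rt
Reagents that add atoms: ozone, [O-][O+]=O
Why: Ozonolysis should cleave only the electron-rich 6,7-alkene, because the 2,3-alkene is deactivated by the allylic acetoxy group, so the 2E geometry is kept and no stereocentre is formed.

Step 2
Reactants: 3 (2E)-3-methyl-6-oxohex-2-en-1-yl acetate
Product: 5 (2E,6R)-6-hydroxy-3,7,7-trimethylnona-2,8-dien-1-yl acetate, via borinate ester 4 (not isolated)
Conditions: (−)-Ipc2BOMe, prenylmagnesium chloride, Et2O/THF, −78 °C to rt; then 3, −78 °C; then H2O2, pH 7 phosphate buffer, MeOH, 0 °C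
Reagents that add atoms: prenylmagnesium chloride, CC(C)=CC[Mg]Cl
Why: Asymmetric allylboration (prenylboration) by the B-prenyldiisopinocampheylborane formed in the flask should pass through a closed chair transition state and deliver the prenyl unit at its γ-carbon, creating the C4 gem-dimethyl/vinyl array and setting the C3 carbinol centre (6R) under control of the isopinocampheyl groups, while the acetate is inert at −78 °C.

Step 3
Reactants: 5 (2E,6R)-6-hydroxy-3,7,7-trimethylnona-2,8-dien-1-yl acetate
Product: 6 (2E,6R)-6-(benzyloxy)-3,7,7-trimethylnona-2,8-dien-1-yl acetate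
Conditions: 2-benzyloxy-1-methylpyridinium triflate (2 equiv), MgO, PhCF3, 85 °C
Reagents that add atoms: 2-benzyloxy-1-methylpyridinium triflate, C[n+]1ccccc1OCc1ccccc1.[O-]S(=O)(=O)C(F)(F)F
Why: Neutral benzyl transfer (O-benzylation with a 2-benzyloxypyridinium salt) should etherify the hindered secondary alcohol without base, so the allylic acetate survives, and the ether blocks oxa-Michael closure onto the later enal.

Step 4
Reactants: 7 benzyl propargyl ether
Product: 9 (E)-3-(benzyloxy)-1-iodoprop-1-ene, via alkenylzirconocene 8 (not isolated)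
Conditions: Cp2Zr(H)Cl, THF, rt; then I2, 0 °C
Reagents that add atoms: iodine, II
Why: Hydrozirconation–iodination should place zirconium at the alkyne terminus by syn addition, and iododemetalation with retention gives the E-iodide.

Step 5
Reactants: 6 (2E,6R)-6-(benzyloxy)-3,7,7-trimethylnona-2,8-dien-1-yl acetate; 9 (E)-3-(benzyloxy)-1-iodoprop-1-ene
Product: 10 (2E,6R,8E,10E)-6,12-bis(benzyloxy)-3,7,7-trimethyldodeca-2,8,10-trien-1-yl acetate
Conditions: Pd(OAc)2 (5 mol %), K2CO3, n-Bu4NCl, DMF, 60 °C
Reagents that add atoms: none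
Why: In this Heck reaction the alkenylpalladium iodide should insert the terminal alkene at CH2 only, and β-hydride elimination can run only toward the new bond because C4 is quaternary, giving the E,E-diene with retention of the iodide geometry, while phosphine-free conditions are expected to leave the allylic acetate un-ionised.

Step 6
Reactants: 10 (2E,6R,8E,10E)-6,12-bis(benzyloxy)-3,7,7-trimethyldodeca-2,8,10-trien-1-yl acetate
Product: 11 (2E,6R,8E,10E)-6,12-bis(benzyloxy)-3,7,7-trimethyldodeca-2,8,10-trien-1-ol
Conditions: K2CO3 (0.2 equiv), MeOH, 0 °C to rt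
Reagents that add atoms: none
Why: Transesterification (methanolysis) should remove the acetate while benzyl ethers and alkenes are inert.

Step 7
Reactants: 11 (2E,6R,8E,10E)-6,12-bis(benzyloxy)-3,7,7-trimethyldodeca-2,8,10-trien-1-ol
Product: 12 (2E,6R,8E,10E)-6,12-bis(benzyloxy)-3,7,7-trimethyldodeca-2,8,10-trienal
Conditions: activated MnO2 (15 equiv), CH2Cl2, rt
Reagents that add atoms: none
Why: Allylic oxidation with MnO2 should convert the only free, allylic hydroxyl into the 2E-enal without isomerisation.

Step 8
Reactants: 12 (2E,6R,8E,10E)-6,12-bis(benzyloxy)-3,7,7-trimethyldodeca-2,8,10-trienal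
Product: 13 (1R,2R,4aS,6R,8aR)-6-(benzyloxy)-2-[(benzyloxy)methyl]-5,5,8a-trimethyl-1,2,4a,5,6,7,8,8a-octahydronaphthalene-1-carbaldehyde (trans-fused; C9 formyl equatorial and C8 benzyloxymethyl axial, both cis to the C10 methyl; H-5, H-8 and H-9 on the opposite face)
Conditions: Me2AlCl (2.0 equiv), CH2Cl2, −78 to −20 °C; aqueous potassium sodium tartrate work-up
Reagents that add atoms: none
Why: Me2AlCl binds the formyl oxygen of the 2E-enal and lowers its LUMO, and the activated C9=C10 dienophile (C2=C3 of 12) then adds across C5 and C8 of the tethered E,E-diene (C8–C11 of 12) in a concerted, asynchronous [4+2] cycloaddition. The closest known reaction type is the Lewis acid-promoted type 1 intramolecular Diels–Alder reaction of 2,8,10-undecatrienals to trans-fused octalins. Ring A closes by the C5–C10 bond as the tether ring, its four-carbon tether C1–C4 held in a chair-like array, and ring B closes by the C8–C9 bond as the cyclohexene formed by the suprafacial cycloaddition itself. C9 and C10 follow from the E geometry of the enal (C11 cis to the C10 methyl), C5 and C8 from the E,E geometry of the diene (C4 and C17 cis), the trans ring fusion from the endo position of the aluminium-bound formyl group with the tether exo, and the absolute sense from the C3 benzyloxy group, which sits equatorial in the chair-like tether next to the C4 gem-dimethyl group and so selects one diene face. The step needs endo over exo selectivity and an intact enal geometry, which the Lewis acid, the low temperature and the E-configured enal should secure; C8 emerges with its CH2OBn group axial and is corrected in step 13 by equilibration of the aldehyde.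

Step 9
Reactants: 13 (1R,2R,4aS,6R,8aR)-6-(benzyloxy)-2-[(benzyloxy)methyl]-5,5,8a-trimethyl-1,2,4a,5,6,7,8,8a-octahydronaphthalene-1-carbaldehyde
Product: 14 6,6,9a-trimethyldodecahydronaphtho[1,2-c]furan-1,7-diol (lactol bridging C11 and C17, cis-fused to ring B, anomeric mixture)
Conditions: H2 (3 atm), Pd(OH)2 on carbon, EtOAc, rt
Reagents that add atoms: none
Why: Heterogeneous catalytic hydrogenation should saturate C6=C7 (no new stereocentre) and hydrogenolyse both benzyl ethers, and the freed axial C17 hydroxyl, cis to the C9 formyl group, should close at once to the five-membered lactol, which masks the aldehyde against reduction.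

Step 10
Reactants: 14 6,6,9a-trimethyldodecahydronaphtho[1,2-c]furan-1,7-diol (lactol)
Product: 16 5-ethenyl-6-(hydroxymethyl)-1,1,4a-trimethyldecahydronaphthalen-2-ol (C9 vinyl equatorial, C8 CH2OH axial, 3R), via open hydroxy aldehyde 15 (not isolated)
Conditions: Ph3PCH3Br (4 equiv), KOtBu (3.9 equiv), THF, 0 to 45 °C
Reagents that add atoms: methyltriphenylphosphonium bromide, C[P+](c1ccccc1)(c1ccccc1)c1ccccc1.[Br-]
Why: In this Wittig methylenation the lactol should open reversibly under the basic conditions to the hydroxy aldehyde 15, whose formyl group is trapped by excess ylide, while C9 keeps its equatorial, thermodynamically preferred configuration and no new stereocentre is formed.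

Step 11
Reactants: 17 methyl but-2-ynoate
Product: 18 methyl (2Z)-3-iodobut-2-enoate
Conditions: NaI, AcOH, 115 °C
Reagents that add atoms: sodium iodide, [Na+].[I-]
Why: Hydroiodination by conjugate addition of iodide and anti protonation should give the Z-iodoenoate stereoselectively.

Step 12
Reactants: 16 5-ethenyl-6-(hydroxymethyl)-1,1,4a-trimethyldecahydronaphthalen-2-ol; 18 methyl (2Z)-3-iodobut-2-enoate
Product: 20 methyl (2Z)-5-[6-hydroxy-2-(hydroxymethyl)-5,5,8a-trimethyldecahydronaphthalen-1-yl]-3-methylpent-2-enoate (8R, CH2OH axial), via B-alkyl borane 19 (not isolated)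
Conditions: 9-BBN (3.5 equiv), THF, rt to 50 °C; then 18, Pd(dppf)Cl2 (5 mol %), AsPh3, aqueous K3PO4, DMF, rt
Reagents that add atoms: none
Why: In this hydroboration/B-alkyl Suzuki–Miyaura sequence 9-BBN should add to the terminal carbon of the vinyl group (the hydroxyls being tied up as borinates), and coupling with the Z-iodide proceeds with retention of alkene geometry to give the 13Z-enoate.

Step 13
Reactants: 20 methyl (2Z)-5-[6-hydroxy-2-(hydroxymethyl)-5,5,8a-trimethyldecahydronaphthalen-1-yl]-3-methylpent-2-enoate
Product: 22 methyl (2Z)-5-[(1R,2S,4aS,6R,8aS)-2-formyl-6-hydroxy-5,5,8a-trimethyldecahydronaphthalen-1-yl]-3-methylpent-2-enoate (target), via axial aldehyde 21 (not isolated)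
Conditions: TEMPO (0.1 equiv), PhI(OAc)2 (1.1 equiv), CH2Cl2, rt; then DBU (0.5 equiv), rt
Reagents that add atoms: none
Why: Nitroxyl-catalysed oxidation should select the primary C17 alcohol over the hindered secondary C3 alcohol, and the resulting axial aldehyde, syn-diaxial to the C10 methyl, should epimerise through its enol to the equatorial 8S aldehyde under thermodynamic control.

**Compound list**

1 | geranyl acetate, (2E)-3,7-dimethylocta-2,6-dien-1-yl acetate | CC(=O)OC/C=C(\C)CCC=C(C)C | starting material
2 | secondary ozonide, (2E)-5-(5,5-dimethyl-1,2,4-trioxolan-3-yl)-3-methylpent-2-en-1-yl acetate | CC(=O)OC/C=C(\C)CCC1OOC(C)(C)O1 | intermediate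
3 | (2E)-3-methyl-6-oxohex-2-en-1-yl acetate | CC(=O)OC/C=C(\C)CCC=O | intermediate
4 | diisopinocampheylborinate ester of 5 | CC(=O)OC/C=C(\C)CC[C@@H](OB([C@@H]1C[C@@H]2C[C@H]([C@H]1C)C2(C)C)[C@@H]1C[C@@H]2C[C@H]([C@H]1C)C2(C)C)C(C)(C)C=C | intermediate
5 | (2E,6R)-6-hydroxy-3,7,7-trimethylnona-2,8-dien-1-yl acetate | CC(=O)OC/C=C(\C)CC[C@@H](O)C(C)(C)C=C | intermediate
6 | (2E,6R)-6-(benzyloxy)-3,7,7-trimethylnona-2,8-dien-1-yl acetate | CC(=O)OC/C=C(\C)CC[C@@H](OCc1ccccc1)C(C)(C)C=C | intermediate
7 | benzyl propargyl ether | C#CCOCc1ccccc1 | starting material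
8 | (E)-[3-(benzyloxy)prop-1-enyl]zirconocene chloride | Cl[Zr](/C=C/COCc1ccccc1)(C1C=CC=C1)C1C=CC=C1 | intermediate
9 | (E)-3-(benzyloxy)-1-iodoprop-1-ene | I/C=C/COCc1ccccc1 | intermediate
10 | (2E,6R,8E,10E)-6,12-bis(benzyloxy)-3,7,7-trimethyldodeca-2,8,10-trien-1-yl acetate | CC(=O)OC/C=C(\C)CC[C@@H](OCc1ccccc1)C(C)(C)/C=C/C=C/COCc1ccccc1 | intermediate
11 | (2E,6R,8E,10E)-6,12-bis(benzyloxy)-3,7,7-trimethyldodeca-2,8,10-trien-1-ol | OC/C=C(\C)CC[C@@H](OCc1ccccc1)C(C)(C)/C=C/C=C/COCc1ccccc1 | intermediate
12 | (2E,6R,8E,10E)-6,12-bis(benzyloxy)-3,7,7-trimethyldodeca-2,8,10-trienal | O=C/C=C(\C)CC[C@@H](OCc1ccccc1)C(C)(C)/C=C/C=C/COCc1ccccc1 | intermediate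
13 | (1R,2R,4aS,6R,8aR)-6-(benzyloxy)-2-[(benzyloxy)methyl]-5,5,8a-trimethyl-1,2,4a,5,6,7,8,8a-octahydronaphthalene-1-carbaldehyde, trans-fused, CHO equatorial, CH2OBn axial | O=C[C@@H]1[C@H](COCc2ccccc2)C=C[C@@H]3C(C)(C)[C@H](OCc2ccccc2)CC[C@@]13C | intermediate
14 | 6,6,9a-trimethyldodecahydronaphtho[1,2-c]furan-1,7-diol, lactol, anomeric mixture | OC3[C@@H]1[C@H](CO3)CC[C@@H]2C(C)(C)[C@H](O)CC[C@@]12C | intermediate
15 | 6-hydroxy-2-(hydroxymethyl)-5,5,8a-trimethyldecahydronaphthalene-1-carbaldehyde, open form of 14 (CHO equatorial, CH2OH axial) | O=C[C@@H]1[C@H](CO)CC[C@@H]2C(C)(C)[C@H](O)CC[C@@]12C | intermediate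
16 | 5-ethenyl-6-(hydroxymethyl)-1,1,4a-trimethyldecahydronaphthalen-2-ol (vinyl equatorial, CH2OH axial) | C=C[C@@H]1[C@H](CO)CC[C@@H]2C(C)(C)[C@H](O)CC[C@@]12C | intermediate
17 | methyl but-2-ynoate | CC#CC(=O)OC | starting material
18 | methyl (2Z)-3-iodobut-2-enoate | COC(=O)/C=C(/C)I | intermediate
19 | B-alkyl-9-BBN adduct of 16 with both hydroxyls as 9-BBN borinates | C(CB1C2CCCC1CCC2)[C@@H]1[C@H](COB3C4CCCC3CCC4)CC[C@@H]2C(C)(C)[C@H](OB3C4CCCC3CCC4)CC[C@@]12C | intermediate
20 | methyl (2Z)-5-[6-hydroxy-2-(hydroxymethyl)-5,5,8a-trimethyldecahydronaphthalen-1-yl]-3-methylpent-2-enoate, 8R (CH2OH axial) | COC(=O)/C=C(/C)CC[C@@H]1[C@H](CO)CC[C@@H]2C(C)(C)[C@H](O)CC[C@@]12C | intermediate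
21 | C8 epimer of the target, formyl group axial (8R) | COC(=O)/C=C(/C)CC[C@@H]1[C@H](C=O)CC[C@@H]2C(C)(C)[C@H](O)CC[C@@]12C | intermediate
22 | methyl (2Z)-5-[(1R,2S,4aS,6R,8aS)-2-formyl-6-hydroxy-5,5,8a-trimethyldecahydronaphthalen-1-yl]-3-methylpent-2-enoate | COC(=O)/C=C(/C)CC[C@@H]1[C@@H](C=O)CC[C@@H]2C(C)(C)[C@H](O)CC[C@@]12C | target

**Step count.** Total: 13 steps. Longest linear sequence: 11 steps (1, 2, 3, 5, 6, 7, 8, 9, 10, 12, 13); steps 4 and 11 prepare the two coupling partners.

**Steps most likely to fail**

Step 8 (key cycloaddition). The exo transition state, which leads to the cis-fused isomer, may compete because the trans-fused endo array must build up a syn-diaxial contact between the C4 and C10 methyl groups. The Lewis acid may also isomerise the enal or ionise the dienylic benzyl ether, and the β,β-disubstituted dienophile may react sluggishly. The fallback is a stepwise ionic Diels–Alder reaction. It sets out from 12: 1,2-bis(trimethylsilyloxy)ethane with catalytic TMSOTf in CH2Cl2 at −78 °C would give the 2-alkenyl-1,3-dioxolane F1. More TMSOTf at −78 to −40 °C would open the acetal to an α,β-unsaturated oxocarbenium ion (a 1-alkoxyallyl cation), which adds stepwise to the diene and recloses to the bicyclic dioxolane F2. Aqueous acetic acid in THF would then hydrolyse F2 and return to the route at 13.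

Step 5 (Heck coupling). Insertion of the neopentyl-type alkene may be slow, zerovalent palladium may ionise the allylic acetate, and re-addition of palladium hydride may erode the diene geometry. The fallback forms the C6–C7 bond by cross-coupling instead. It sets out from 6: cross-metathesis with vinylboronic acid pinacol ester (second-generation Grubbs catalyst, CH2Cl2, 40 °C) would give the (E)-alkenylboronate F3. Suzuki–Miyaura coupling of F3 with iodide 9 (Pd(dppf)Cl2, aqueous K3PO4, THF, rt), in which oxidative addition of the alkenyl iodide should outpace ionisation of the trisubstituted allylic acetate, would return to the route at 10.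

Step 10 (methylenation of the lactol). Ring opening of the lactol may be incomplete, the ylide may attack slowly at a formyl group flanked by quaternary C10, and the base may epimerise or degrade the hydroxy aldehyde. The fallback keeps the benzyl ethers until the side chain is in place. It sets out from 13: Ph3P=CH2 in THF on the free aldehyde would give the vinyl diene F4. 9-BBN, which hydroborates only the vinyl group, would give the B-alkyl borane F5, and coupling of F5 with 18 under the conditions of step 12 would give the enoate F6. H2 with RhCl(PPh3)3 in benzene would saturate only C6=C7 to give the bis(benzyl ether) F7. BCl3 with pentamethylbenzene in CH2Cl2 at −78 °C would remove both benzyl groups from F7 and return to the route at 20.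

**Further compounds**

F1 | step 8 | 2-[(1E,5R,7E,9E)-5,11-bis(benzyloxy)-2,6,6-trimethylundeca-1,7,9-trien-1-yl]-1,3-dioxolane | O1CCOC1/C=C(\C)CC[C@@H](OCc2ccccc2)C(C)(C)/C=C/C=C/COCc2ccccc2
F2 | step 8 | 1,3-dioxolane acetal of 13 | O1CCOC1[C@@H]3[C@H](COCc2ccccc2)C=C[C@@H]4C(C)(C)[C@H](OCc2ccccc2)CC[C@@]34C
F3 | step 5 | (2E,6R,8E)-6-(benzyloxy)-3,7,7-trimethyl-9-(4,4,5,5-tetramethyl-1,3,2-dioxaborolan-2-yl)nona-2,8-dien-1-yl acetate | CC(=O)OC/C=C(\C)CC[C@@H](OCc1ccccc1)C(C)(C)/C=C/B1OC(C)(C)C(C)(C)O1
F4 | step 10 | 9-vinyl analogue of 13 (CHO replaced by CH=CH2, benzyl ethers and C6=C7 retained) | C=C[C@@H]1[C@H](COCc2ccccc2)C=C[C@@H]3C(C)(C)[C@H](OCc2ccccc2)CC[C@@]13C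
F5 | step 10 | B-alkyl-9-BBN adduct of F4 (boron on the terminal carbon of the former vinyl group) | C(CB1C2CCCC1CCC2)[C@@H]1[C@H](COCc2ccccc2)C=C[C@@H]3C(C)(C)[C@H](OCc2ccccc2)CC[C@@]13C
F6 | step 10 | 3,17-bis(benzyl ether) of 20 with C6=C7 retained | COC(=O)/C=C(/C)CC[C@@H]1[C@H](COCc2ccccc2)C=C[C@@H]3C(C)(C)[C@H](OCc2ccccc2)CC[C@@]13C
F7 | step 10 | 3,17-bis(benzyl ether) of 20 | COC(=O)/C=C(/C)CC[C@@H]1[C@H](COCc2ccccc2)CC[C@@H]3C(C)(C)[C@H](OCc2ccccc2)CC[C@@]13C
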